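All runs come from a simulation with made-up constants, noise included.

Reagent left over is the quantity to watch. At 8.00 min, Tuesday's readings put the reagent left at 10.1% of the starting material charged, counting one reagent spent per product turnover.

| setting | Tuesday's | Saturday's | violet | green |
|---|---|---|---|---|
| starting material | 0.0050 M | 0.0050 M | 0.0050 M | 0.0050 M |
| reagent | 0.55 equiv | 0.84 equiv | 0.800 equiv | 1.20 equiv |
| free catalyst | 0.5 mol% | 0.5 mol% | 0.5 mol% | 0.5 mol% |
| second catalyst | 2 mol% | 2 mol% | 2 mol% | 2 mol% |
| remark | run made earlier | run made earlier |  |  |
| time |  |  | 12 min | 12 min |

| run | time / min | intermediate / % | product / % | starting material / % |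
|---|---|---|---|---|
| Tuesday's | 1.00 | 75.9 | 9.4 | 16.3 |
| Tuesday's | 3.00 | 72.0 | 27.4 | 0.6 |
| Tuesday's | 5.00 | 62.5 | 36.6 | 0.1 |
| Tuesday's | 8.00 | 54.6 | 44.9 | 0 |
| Saturday's | 1.00 | 72.1 | 12.0 | 16.8 |
| Saturday's | 3.00 | 60.8 | 38.5 | 2.2 |
| Saturday's | 5.00 | 47.1 | 51.4 | 0.7 |
| Saturday's | 8.00 | 37.6 | 62.9 | 0.1 |

(each reading ± 0.5 percentage points)

- the earlier runs were read with a standard deviation of 0.5 percentage points

* which one finishes higher in amount of intermediate, in percent of the starting material charged ("neither" within 2 percentage points) (violet / green / neither)
* amount of intermediate at the end, in percent of the starting material charged, violet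
* amount of intermediate at the end, in percent of the starting material charged, green

The reckoning here climbs a ladder of times, fastest first, with concentrations as fractions of the starting material charged.

1. Starting material: Tuesday's first reading gives a half-life of 0.382 min. Intermediate therefore appears on average 0.551 min after the start.

2. Intermediate: the rate of product divided by c(intermediate)·c(reagent), integrated between the readings at 3.00 min and 8.00 min, gives 0.324 min⁻¹ in Tuesday's run and 0.329 min⁻¹ in Saturday's. Their mean is the turnover constant κ, 0.326 min⁻¹. At violet's full charge of reagent, the reckoned half-life of intermediate is 2.65 min, longer than the half-life of starting material read in Tuesday's run.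

3. Ratio: ln[c(intermediate)/c(reagent)] moves at κ times (one minus the equivalents). Violet's ratio thus doubles every 10.6 min, slower than the previous rung. In the step from intermediate to product, reagent is violet's limiting reagent, with room for 80.0% product.

4. End: the ratio starts at one over the equivalents and runs for 12 min less the delay. It reaches 2.64 in violet and 0.395 in green. Intermediate equals the ratio times (one minus the equivalents), over (the ratio minus one): 32.2% in violet, 13.0% in green.

The forecast says violet, with 32% and 13%, on “clean second-order behaviour”; the reckoning here, from the same readings, stands at 32.2% and 13.0%.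

The flask gives violet: 32.1% in violet, 13.0% in green.

    reagent + second catalyst + intermediate → second catalyst + product (k = 11000 L² mol⁻² s⁻¹)
    starting material + free catalyst → free catalyst + intermediate (k = 1200 L mol⁻¹ s⁻¹)

The neighbour is violet with 0.480 equiv of reagent. With κ at 0.326 min⁻¹, its ratio reaches 14.6, which reckons 55.8% intermediate. The simulated neighbour ends with 55.8% intermediate and 44.2% product, and 7.86% of its own reagent charge remains.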